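Chain numbered C1 (alkyne CH) to C15 (ethyl CH3); the ring oxygen joins C9 and C13.
1. Cuts: the C7 acetate; the enyne C1–C4 back to a vinyl group on C5; C12–Br and C10–Cl back to alcohols (each with inversion); O–C13 of the oxane; C7–C8 (aldol); the furan–C9 acyl bond.
2. Forward: 2-acetyl-5-ethylfuran and (R)-2-chloropent-4-enal are joined at C7–C8, the C9 ketone is reduced, and the anodic Achmatowicz ring expansion closes the only ring; the ring halogens follow, then the enyne, then the acetate.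
3. Enabling feature: ring atoms C10–C13 (heteroatoms at C10 and C12, ethyl on C13) are the four carbons of 2-ethylfuran and the C9 carbinol sits on its free α-position, so closure of O–C13 gives the six-membered ring.
4. Stereochemistry: C6 by enamine-catalysed α-chlorination; C7 by Cornforth-controlled aldol addition (1,2-anti); C9 by Noyori transfer hydrogenation; C13 by axial hydride delivery to the oxocarbenium ion (2,6-cis).
5. C12: bulky hydride gives the axial alcohol, bromide enters with inversion; C10: small hydride gives the equatorial alcohol, chloride enters with inversion; the 3E alkene comes from cross-metathesis.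

Key step: step 6

Abbreviations: TBS = tert-butyldimethylsilyl; Bpin = 4,4,5,5-tetramethyl-1,3,2-dioxaborolan-2-yl; side chain A = (2S,3R)-2-(TBSO)-3-chlorohex-5-en-1-yl (C8 to C4 of the target chain plus one terminal CH2).
Assumption: the catalyst antipodes written in steps 2 and 5 are those expected to give (R)-4 and (1R)-7; if either sense proves opposite, the mirror-image catalyst is used.

Step 1
Reactants: 1 2-ethylfuran
Product: 2 1-(5-ethylfuran-2-yl)ethan-1-one
Conditions: Ac2O, BF3·OEt2 (cat.), 0 °C → rt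
Reagents that add atoms: acetic anhydride, CC(=O)OC(C)=O
Why: Friedel–Crafts acylation of a 2-alkylfuran goes to the free α-position, giving the methyl ketone whose carbonyl carbon becomes C9 and whose methyl group becomes C8.

Step 2
Reactants: 3 pent-4-enal
Product: 4 (2R)-2-chloropent-4-enal
Conditions: N-chlorosuccinimide, (2S,5S)-2,5-diphenylpyrrolidine (10 mol%), CH2Cl2, 0 °C → rt; pentane extraction, solution used at once
Reagents that add atoms: N-chlorosuccinimide, O=C1CCC(=O)N1Cl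
Why: Enamine-catalysed electrophilic α-chlorination of an aldehyde sets C6 under catalyst control; the product is configurationally labile and is therefore carried on without chromatography.

Step 3
Reactants: 2 1-(5-ethylfuran-2-yl)ethan-1-one; 4 (2R)-2-chloropent-4-enal
Product: 5 (3S,4R)-4-chloro-1-(5-ethylfuran-2-yl)-3-hydroxyhept-6-en-1-one
Conditions: lithium diisopropylamide, THF, −78 °C, 2 then 4; aq. NH4Cl at −78 °C
Reagents that add atoms: none
Why: Lithium aldol addition of a methyl ketone enolate to an α-chloroaldehyde follows the Cornforth model (C–Cl anti to C=O, attack past hydrogen), so the 1,2-anti chlorohydrin (C6 R, C7 S) should predominate, and the cold quench prevents epoxide closure of the aldolate.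

Step 4
Reactants: 5 (3S,4R)-4-chloro-1-(5-ethylfuran-2-yl)-3-hydroxyhept-6-en-1-one
Product: 6 (3S,4R)-3-(TBSO)-4-chloro-1-(5-ethylfuran-2-yl)hept-6-en-1-one
Conditions: TBSOTf, 2,6-lutidine, CH2Cl2, −78 → 0 °C
Reagents that add atoms: tert-butyldimethylsilyl triflate, CC(C)(C)[Si](C)(C)OS(=O)(=O)C(F)(F)F
Why: Silylation of the β-hydroxy ketone with a silyl triflate and a hindered base masks the C7 hydroxyl (the later acetate site) without elimination, so that only the C9 hydroxyl is free in the key step.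

Step 5
Reactants: 6 (3S,4R)-3-(TBSO)-4-chloro-1-(5-ethylfuran-2-yl)hept-6-en-1-one
Product: 7 (1R,3S,4R)-3-(TBSO)-4-chloro-1-(5-ethylfuran-2-yl)hept-6-en-1-ol
Conditions: RuCl(p-cymene)[(R,R)-TsDPEN] (2 mol%), HCO2H/Et3N (5:2), CH2Cl2, rt
Reagents that add atoms: none
Why: Noyori asymmetric transfer hydrogenation of a 2-acylfuran is catalyst-controlled, the furyl group taking the aryl role, so the (R,R)-ligand should give the (R)-C9 carbinol whatever the remote C7 centre; alkene, chloride and silyl ether are inert.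

Step 6
Reactants: 7 (1R,3S,4R)-3-(TBSO)-4-chloro-1-(5-ethylfuran-2-yl)hept-6-en-1-ol
Product: 10 (2R)-2-A-6-ethyl-6-hydroxy-2H-pyran-3(6H)-one (C6 epimers), via 2,5-dimethoxy-2,5-dihydrofuran 8 (not isolated), via cis-enedione 9 (not isolated)
Conditions: undivided cell, graphite anode, platinum cathode, NH4Br (0.2 equiv), MeOH, −10 °C, constant current, about 2.1 F per mol; then 0.1 M aq. H2SO4, THF, 0 °C → rt
Reagents that add atoms: water, O (the new oxygen of 10); methanol, CO (its atoms stay only in 8)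
Why: Bromine generated at the anode from the bromide mediator attacks the furan and methanol is taken up at both α-carbons to give 8; dilute acid then hydrolyses both ketal carbons to the Z-enedione 9. The C9 hydroxyl closes onto the C13 carbonyl as a hemiketal (6-exo-trig, O–C13 bond), which forms the oxane ring with the C10 ketone and the C11–C12 alkene in place. The closest known reaction type is the Achmatowicz rearrangement run electrochemically (anodic 2,5-dimethoxylation of a furfuryl alcohol, then acid). No lasting stereocentre is made: C9 passes through unchanged and the C13 hemiketal forms as an anomeric mixture that step 7 erases. The step needs oxidation of the furan in preference to the terminal alkene; the 2,5-dialkylfuran is by far the most electron-rich π-system, and limiting the charge keeps the standing bromine concentration low, while the silyl ether and the secondary chloride are inert.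

Step 7
Reactants: 10 (2R)-2-A-6-ethyl-6-hydroxy-2H-pyran-3(6H)-one
Product: 11 (2R,6S)-2-A-6-ethyl-2H-pyran-3(6H)-one
Conditions: Et3SiH, CF3CO2H, CH2Cl2, −40 °C
Reagents that add atoms: none
Why: Ionic hydrogenation: acid ionises the hemiketal to a cyclic oxocarbenium ion at C13 and the silane adds axially (chair-like transition state, C9 side chain pseudo-equatorial), which should give the 2,6-cis ring; the enone is not reduced at this temperature.

Step 8
Reactants: 11 (2R,6S)-2-A-6-ethyl-2H-pyran-3(6H)-one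
Product: 12 (2R,5R,6S)-2-A-6-ethyl-5-Bpin-oxan-3-one
Conditions: B2pin2, CuCl (5 mol%), DPEphos (5 mol%), NaOtBu (10 mol%), MeOH (2 equiv), THF, rt
Reagents that add atoms: bis(pinacolato)diboron, CC1(C)OB(OC1(C)C)B1OC(C)(C)C(C)(C)O1
Why: Copper-catalysed conjugate borylation of a cyclic enone places boron on the β-carbon C12 and so tells C12 from C11; addition anti to the neighbouring ethyl group is expected, but the C12 configuration is reset in steps 12 and 13, and the unactivated alkene and alkyl chloride react far more slowly than the enone.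

Step 9
Reactants: 12 (2R,5R,6S)-2-A-6-ethyl-5-Bpin-oxan-3-one
Product: 13 (2R,3S,5R,6S)-2-A-6-ethyl-5-Bpin-oxan-3-ol
Conditions: NaBH4, MeOH, −40 °C
Reagents that add atoms: none
Why: A small hydride attacks an oxan-3-one axially (the only syn-axial partner is the C12 hydrogen, position 1 being oxygen), which should give the equatorial C10 alcohol trans to the C9 side chain.

Step 10
Reactants: 13 (2R,3S,5R,6S)-2-A-6-ethyl-5-Bpin-oxan-3-ol
Product: 14 (2R,3S,5R,6S)-2-A-6-ethyl-5-Bpin-oxan-3-yl pivalate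
Conditions: t-BuCOCl, pyridine, DMAP (cat.), CH2Cl2, 0 °C → rt
Reagents that add atoms: pivaloyl chloride, CC(C)(C)C(Cl)=O
Why: Acylation of the equatorial alcohol gives a pivalate that withstands perborate, periodinane and the hindered borohydride and is orthogonal to the C7 silyl ether.

Step 11
Reactants: 14 (2R,3S,5R,6S)-2-A-6-ethyl-5-Bpin-oxan-3-yl pivalate
Product: 15 (2R,3S,5R,6S)-2-A-6-ethyl-5-hydroxyoxan-3-yl pivalate
Conditions: NaBO3·4H2O, THF/H2O (1:1), rt
Reagents that add atoms: sodium perborate, [Na+].[O-]OB=O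
Why: Perborate oxidation of the C–B bond proceeds by 1,2-migration with retention and is mild enough for the ester, the silyl ether and the chloride.

Step 12
Reactants: 15 (2R,3S,5R,6S)-2-A-6-ethyl-5-hydroxyoxan-3-yl pivalate
Product: 16 (2R,3S,6S)-2-A-6-ethyl-5-oxooxan-3-yl pivalate
Conditions: Dess–Martin periodinane, NaHCO3, CH2Cl2, 0 °C → rt
Reagents that add atoms: none
Why: Dess–Martin oxidation gives the C12 ketone under buffered, non-basic conditions and removes the C12 centre of step 8 whatever its configuration; the equatorial ethyl group at the adjacent C13 is the stable arrangement.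

Step 13
Reactants: 16 (2R,3S,6S)-2-A-6-ethyl-5-oxooxan-3-yl pivalate
Product: 17 (2R,3S,5S,6S)-2-A-6-ethyl-5-hydroxyoxan-3-yl pivalate
Conditions: LiBH(s-Bu)3 (L-Selectride), THF, −78 °C; aq. NH4Cl
Reagents that add atoms: none
Why: The bulky hydride attacks a 2-alkyl-oxan-3-one from the equatorial direction, which should give the axial C12 alcohol cis to the ethyl group, the arrangement needed for invertive bromination.

Step 14
Reactants: 17 (2R,3S,5S,6S)-2-A-6-ethyl-5-hydroxyoxan-3-yl pivalate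
Product: 18 (2R,3S,5R,6S)-5-bromo-2-A-6-ethyloxan-3-yl pivalate
Conditions: CBr4, P(n-Oct)3, toluene, 70 °C
Reagents that add atoms: carbon tetrabromide, BrC(Br)(Br)Br
Why: Appel bromination (oxyphosphonium ion, SN2 by bromide entering equatorially) inverts C12 to the equatorial bromide trans to the ethyl group.

Step 15
Reactants: 18 (2R,3S,5R,6S)-5-bromo-2-A-6-ethyloxan-3-yl pivalate
Product: 19 (2R,3S,5R,6S)-5-bromo-2-A-6-ethyloxan-3-ol
Conditions: i-Bu2AlH, CH2Cl2, −78 °C; aq. potassium sodium tartrate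
Reagents that add atoms: none
Why: Hydride cleavage of the pivalate at low temperature frees the C10 alcohol without touching the secondary halides, the alkene or the silyl ether.

Step 16
Reactants: 19 (2R,3S,5R,6S)-5-bromo-2-A-6-ethyloxan-3-ol
Product: 20 (2R,3R,5R,6S)-5-bromo-3-chloro-2-A-6-ethyloxane
Conditions: CCl4, P(n-Oct)3, toluene, 80 °C
Reagents that add atoms: carbon tetrachloride, ClC(Cl)(Cl)Cl
Why: Appel chlorination converts the equatorial alcohol through its oxyphosphonium ion into the axial chloride with inversion (SN2, chloride entering axially past only the axial C12 hydrogen), which sets C10–Cl cis to the C9 side chain.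

Step 17
Reactants: 20 (2R,3R,5R,6S)-5-bromo-3-chloro-2-A-6-ethyloxane
Product: 21 (2E,5R,6S)-7-[(2R,3R,5R,6S)-5-bromo-3-chloro-6-ethyloxan-2-yl]-6-(TBSO)-5-chlorohept-2-enal
Conditions: (E)-crotonaldehyde (10 equiv), second-generation Grubbs catalyst RuCl2(=CHPh)(H2IMes)(PCy3) (5 mol%), CH2Cl2, 40 °C
Reagents that add atoms: (E)-crotonaldehyde, C/C=C/C=O
Why: Cross-metathesis of the terminal alkene with excess crotonaldehyde gives the E-enal under thermodynamic control, turning the vinyl group into C4=C3 with C2 as aldehyde.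

Step 18
Reactants: 21 (2E,5R,6S)-7-[(2R,3R,5R,6S)-5-bromo-3-chloro-6-ethyloxan-2-yl]-6-(TBSO)-5-chlorohept-2-enal
Product: 22 tert-butyl({(2S,3R,5E)-1-[(2R,3R,5R,6S)-5-bromo-3-chloro-6-ethyloxan-2-yl]-3-chlorooct-5-en-7-yn-2-yl}oxy)dimethylsilane
Conditions: Me3SiCHN2, lithium diisopropylamide, THF, −78 → 0 °C; aq. NH4Cl
Reagents that add atoms: trimethylsilyldiazomethane, C[Si](C)(C)C=[N+]=[N-]
Why: Colvin rearrangement: the lithiated silyldiazomethane adds to the aldehyde, Peterson-type loss of silanolate and then of nitrogen gives an alkylidene carbene, and 1,2-hydrogen shift gives the terminal alkyne (C1) with the E-alkene intact; addition at −78 °C should outrun deprotonation at C5.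

Step 19
Reactants: 22 tert-butyl({(2S,3R,5E)-1-[(2R,3R,5R,6S)-5-bromo-3-chloro-6-ethyloxan-2-yl]-3-chlorooct-5-en-7-yn-2-yl}oxy)dimethylsilane
Product: 23 (2S,3R,5E)-1-[(2R,3R,5R,6S)-5-bromo-3-chloro-6-ethyloxan-2-yl]-3-chlorooct-5-en-7-yn-2-ol
Conditions: HF·pyridine, pyridine, THF, 0 °C → rt
Reagents that add atoms: none
Why: Fluoride-mediated desilylation under acidic, non-basic conditions frees the C7 alcohol without closing the chlorohydrin to an epoxide; alkyne and halides survive.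

Step 20
Reactants: 23 (2S,3R,5E)-1-[(2R,3R,5R,6S)-5-bromo-3-chloro-6-ethyloxan-2-yl]-3-chlorooct-5-en-7-yn-2-ol
Product: 24 (2S,3R,5E)-1-[(2R,3R,5R,6S)-5-bromo-3-chloro-6-ethyloxan-2-yl]-3-chlorooct-5-en-7-yn-2-yl acetate
Conditions: Ac2O, pyridine, DMAP (cat.), CH2Cl2, 0 °C → rt
Reagents that add atoms: acetic anhydride, CC(=O)OC(C)=O
Why: Acylation of the C7 alcohol under nucleophilic catalysis completes the target without disturbing any stereocentre.

Compound list
1 | 2-ethylfuran | CCc1ccco1 | starting material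
2 | 1-(5-ethylfuran-2-yl)ethan-1-one | CCc1ccc(o1)C(C)=O | intermediate
3 | pent-4-enal | C=CCCC=O | starting material
4 | (2R)-2-chloropent-4-enal | C=CC[C@@H](Cl)C=O | intermediate
5 | (3S,4R)-4-chloro-1-(5-ethylfuran-2-yl)-3-hydroxyhept-6-en-1-one | CCc1ccc(o1)C(=O)C[C@H](O)[C@H](Cl)CC=C | intermediate
6 | (3S,4R)-3-[(tert-butyldimethylsilyl)oxy]-4-chloro-1-(5-ethylfuran-2-yl)hept-6-en-1-one | CCc1ccc(o1)C(=O)C[C@H](O[Si](C)(C)C(C)(C)C)[C@H](Cl)CC=C | intermediate
7 | (1R,3S,4R)-3-[(tert-butyldimethylsilyl)oxy]-4-chloro-1-(5-ethylfuran-2-yl)hept-6-en-1-ol | CCc1ccc(o1)[C@H](O)C[C@H](O[Si](C)(C)C(C)(C)C)[C@H](Cl)CC=C | intermediate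
8 | (1R,3S,4R)-3-[(tert-butyldimethylsilyl)oxy]-4-chloro-1-(5-ethyl-2,5-dimethoxy-2,5-dihydrofuran-2-yl)hept-6-en-1-ol (ketal epimers; not isolated) | CCC1(OC)C=CC(OC)(O1)[C@H](O)C[C@H](O[Si](C)(C)C(C)(C)C)[C@H](Cl)CC=C | intermediate
9 | (4Z,7R,9S,10R)-9-[(tert-butyldimethylsilyl)oxy]-10-chloro-7-hydroxytrideca-4,12-diene-3,6-dione (not isolated) | CCC(=O)/C=C\C(=O)[C@H](O)C[C@H](O[Si](C)(C)C(C)(C)C)[C@H](Cl)CC=C | intermediate
10 | (2R)-2-{(2S,3R)-2-[(tert-butyldimethylsilyl)oxy]-3-chlorohex-5-en-1-yl}-6-ethyl-6-hydroxy-2H-pyran-3(6H)-one (C6 epimers) | CCC1(O)C=CC(=O)[C@@H](C[C@H](O[Si](C)(C)C(C)(C)C)[C@H](Cl)CC=C)O1 | intermediate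
11 | (2R,6S)-2-{(2S,3R)-2-[(tert-butyldimethylsilyl)oxy]-3-chlorohex-5-en-1-yl}-6-ethyl-2H-pyran-3(6H)-one | CC[C@H]1C=CC(=O)[C@@H](C[C@H](O[Si](C)(C)C(C)(C)C)[C@H](Cl)CC=C)O1 | intermediate
12 | (2R,5R,6S)-2-{(2S,3R)-2-[(tert-butyldimethylsilyl)oxy]-3-chlorohex-5-en-1-yl}-6-ethyl-5-(4,4,5,5-tetramethyl-1,3,2-dioxaborolan-2-yl)oxan-3-one | CC[C@H]1[C@H](B2OC(C)(C)C(C)(C)O2)CC(=O)[C@@H](C[C@H](O[Si](C)(C)C(C)(C)C)[C@H](Cl)CC=C)O1 | intermediate
13 | (2R,3S,5R,6S)-2-{(2S,3R)-2-[(tert-butyldimethylsilyl)oxy]-3-chlorohex-5-en-1-yl}-6-ethyl-5-(4,4,5,5-tetramethyl-1,3,2-dioxaborolan-2-yl)oxan-3-ol | CC[C@H]1[C@H](B2OC(C)(C)C(C)(C)O2)C[C@H](O)[C@@H](C[C@H](O[Si](C)(C)C(C)(C)C)[C@H](Cl)CC=C)O1 | intermediate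
14 | (2R,3S,5R,6S)-2-{(2S,3R)-2-[(tert-butyldimethylsilyl)oxy]-3-chlorohex-5-en-1-yl}-6-ethyl-5-(4,4,5,5-tetramethyl-1,3,2-dioxaborolan-2-yl)oxan-3-yl 2,2-dimethylpropanoate | CC[C@H]1[C@H](B2OC(C)(C)C(C)(C)O2)C[C@H](OC(=O)C(C)(C)C)[C@@H](C[C@H](O[Si](C)(C)C(C)(C)C)[C@H](Cl)CC=C)O1 | intermediate
15 | (2R,3S,5R,6S)-2-{(2S,3R)-2-[(tert-butyldimethylsilyl)oxy]-3-chlorohex-5-en-1-yl}-6-ethyl-5-hydroxyoxan-3-yl 2,2-dimethylpropanoate | CC[C@H]1[C@H](O)C[C@H](OC(=O)C(C)(C)C)[C@@H](C[C@H](O[Si](C)(C)C(C)(C)C)[C@H](Cl)CC=C)O1 | intermediate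
16 | (2R,3S,6S)-2-{(2S,3R)-2-[(tert-butyldimethylsilyl)oxy]-3-chlorohex-5-en-1-yl}-6-ethyl-5-oxooxan-3-yl 2,2-dimethylpropanoate | CC[C@H]1C(=O)C[C@H](OC(=O)C(C)(C)C)[C@@H](C[C@H](O[Si](C)(C)C(C)(C)C)[C@H](Cl)CC=C)O1 | intermediate
17 | (2R,3S,5S,6S)-2-{(2S,3R)-2-[(tert-butyldimethylsilyl)oxy]-3-chlorohex-5-en-1-yl}-6-ethyl-5-hydroxyoxan-3-yl 2,2-dimethylpropanoate | CC[C@H]1[C@@H](O)C[C@H](OC(=O)C(C)(C)C)[C@@H](C[C@H](O[Si](C)(C)C(C)(C)C)[C@H](Cl)CC=C)O1 | intermediate
18 | (2R,3S,5R,6S)-5-bromo-2-{(2S,3R)-2-[(tert-butyldimethylsilyl)oxy]-3-chlorohex-5-en-1-yl}-6-ethyloxan-3-yl 2,2-dimethylpropanoate | CC[C@H]1[C@H](Br)C[C@H](OC(=O)C(C)(C)C)[C@@H](C[C@H](O[Si](C)(C)C(C)(C)C)[C@H](Cl)CC=C)O1 | intermediate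
19 | (2R,3S,5R,6S)-5-bromo-2-{(2S,3R)-2-[(tert-butyldimethylsilyl)oxy]-3-chlorohex-5-en-1-yl}-6-ethyloxan-3-ol | CC[C@H]1[C@H](Br)C[C@H](O)[C@@H](C[C@H](O[Si](C)(C)C(C)(C)C)[C@H](Cl)CC=C)O1 | intermediate
20 | tert-butyl({(2S,3R)-1-[(2R,3R,5R,6S)-5-bromo-3-chloro-6-ethyloxan-2-yl]-3-chlorohex-5-en-2-yl}oxy)dimethylsilane | CC[C@H]1[C@H](Br)C[C@@H](Cl)[C@@H](C[C@H](O[Si](C)(C)C(C)(C)C)[C@H](Cl)CC=C)O1 | intermediate
21 | (2E,5R,6S)-7-[(2R,3R,5R,6S)-5-bromo-3-chloro-6-ethyloxan-2-yl]-6-[(tert-butyldimethylsilyl)oxy]-5-chlorohept-2-enal | CC[C@H]1[C@H](Br)C[C@@H](Cl)[C@@H](C[C@H](O[Si](C)(C)C(C)(C)C)[C@H](Cl)C/C=C/C=O)O1 | intermediate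
22 | tert-butyl({(2S,3R,5E)-1-[(2R,3R,5R,6S)-5-bromo-3-chloro-6-ethyloxan-2-yl]-3-chlorooct-5-en-7-yn-2-yl}oxy)dimethylsilane | CC[C@H]1[C@H](Br)C[C@@H](Cl)[C@@H](C[C@H](O[Si](C)(C)C(C)(C)C)[C@H](Cl)C/C=C/C#C)O1 | intermediate
23 | (2S,3R,5E)-1-[(2R,3R,5R,6S)-5-bromo-3-chloro-6-ethyloxan-2-yl]-3-chlorooct-5-en-7-yn-2-ol | CC[C@H]1[C@H](Br)C[C@@H](Cl)[C@@H](C[C@H](O)[C@H](Cl)C/C=C/C#C)O1 | intermediate
24 | (2S,3R,5E)-1-[(2R,3R,5R,6S)-5-bromo-3-chloro-6-ethyloxan-2-yl]-3-chlorooct-5-en-7-yn-2-yl acetate | CC[C@H]1[C@H](Br)C[C@@H](Cl)[C@@H](C[C@H](OC(C)=O)[C@H](Cl)C/C=C/C#C)O1 | target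

Total steps: 20. Longest linear sequence: 19 steps (step 1 or step 2, then steps 3 to 20).

Steps most likely to fail
1. Step 16. Displacement at the equatorial C10 oxyphosphonium ion may be slow, so that participation by the ring oxygen (anti-periplanar to the leaving group, leading to ring contraction) or elimination takes over. Fallback: setting out from 19, the alcohol is converted into the chloromethanesulfonate F1 (ClCH2SO2Cl, pyridine, CH2Cl2, 0 °C). This isolated ester is then displaced by chloride in a separate bimolecular substitution (LiCl, DMF, 40 °C), which comes back to the route at 20. The secondary ring bromide would need axial attack and should exchange far more slowly than the activated sulfonate.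
2. Step 9. If the boryl group of 12 lies axial, hydride may be delivered to the wrong face of the C10 carbonyl and erode the C10 configuration. Fallback: setting out from 12, LiBH(s-Bu)3 (THF, −78 °C) is used on purpose; it attacks from the equatorial direction whatever the orientation at C12 and should give the axial C10 alcohol F2. Mitsunobu reaction with 4-nitrobenzoic acid (PPh3, diisopropyl azodicarboxylate, toluene) inverts C10 to the equatorial 4-nitrobenzoate F3, and methanolysis (K2CO3, MeOH) comes back to the route at 13.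
3. Step 18. Base may remove HCl across C5–C6 of the enal (vinylogous elimination) before the alkyne forms. Fallback: setting out from 20, ozonolysis (O3, CH2Cl2, −78 °C; then Me2S) gives the aldehyde F4. Takai olefination (CrCl2, CHI3, THF/dioxane) gives the (E)-vinyl iodide F5, and Sonogashira coupling with trimethylsilylacetylene (Pd(PPh3)4, CuI, Et3N) gives the silyl enyne F6. K2CO3 in MeOH then removes the alkynyl silane and the route is rejoined at 22.

Further compounds
F1 | step 16 | (2R,3S,5R,6S)-5-bromo-2-{(2S,3R)-2-[(tert-butyldimethylsilyl)oxy]-3-chlorohex-5-en-1-yl}-6-ethyloxan-3-yl chloromethanesulfonate | CC[C@H]1[C@H](Br)C[C@H](OS(=O)(=O)CCl)[C@@H](C[C@H](O[Si](C)(C)C(C)(C)C)[C@H](Cl)CC=C)O1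
F2 | step 9 | (2R,3R,5R,6S)-2-{(2S,3R)-2-[(tert-butyldimethylsilyl)oxy]-3-chlorohex-5-en-1-yl}-6-ethyl-5-(4,4,5,5-tetramethyl-1,3,2-dioxaborolan-2-yl)oxan-3-ol | CC[C@H]1[C@H](B2OC(C)(C)C(C)(C)O2)C[C@@H](O)[C@@H](C[C@H](O[Si](C)(C)C(C)(C)C)[C@H](Cl)CC=C)O1
F3 | step 9 | (2R,3S,5R,6S)-2-{(2S,3R)-2-[(tert-butyldimethylsilyl)oxy]-3-chlorohex-5-en-1-yl}-6-ethyl-5-(4,4,5,5-tetramethyl-1,3,2-dioxaborolan-2-yl)oxan-3-yl 4-nitrobenzoate | CC[C@H]1[C@H](B2OC(C)(C)C(C)(C)O2)C[C@H](OC(=O)c2ccc(cc2)[N+](=O)[O-])[C@@H](C[C@H](O[Si](C)(C)C(C)(C)C)[C@H](Cl)CC=C)O1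
F4 | step 18 | (3R,4S)-5-[(2R,3R,5R,6S)-5-bromo-3-chloro-6-ethyloxan-2-yl]-4-[(tert-butyldimethylsilyl)oxy]-3-chloropentanal | CC[C@H]1[C@H](Br)C[C@@H](Cl)[C@@H](C[C@H](O[Si](C)(C)C(C)(C)C)[C@H](Cl)CC=O)O1
F5 | step 18 | tert-butyl({(2S,3R,5E)-1-[(2R,3R,5R,6S)-5-bromo-3-chloro-6-ethyloxan-2-yl]-3-chloro-6-iodohex-5-en-2-yl}oxy)dimethylsilane | CC[C@H]1[C@H](Br)C[C@@H](Cl)[C@@H](C[C@H](O[Si](C)(C)C(C)(C)C)[C@H](Cl)C/C=C/I)O1
F6 | step 18 | tert-butyl({(2S,3R,5E)-1-[(2R,3R,5R,6S)-5-bromo-3-chloro-6-ethyloxan-2-yl]-3-chloro-8-(trimethylsilyl)oct-5-en-7-yn-2-yl}oxy)dimethylsilane | CC[C@H]1[C@H](Br)C[C@@H](Cl)[C@@H](C[C@H](O[Si](C)(C)C(C)(C)C)[C@H](Cl)C/C=C/C#C[Si](C)(C)C)O1
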